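## The problem

The target (20) is a 5,7-dihydroxyflavanone (rings A and C). Its ring B is fused through C4'–O and C5'–C to a 2,2-dimethyldihydropyran with a secondary hydroxyl at C3'', and carries a prenyl group at C2' beside a free 3'-hydroxyl. There are two stereocentres, C2 of ring C (S) and C3'' of the pyran (S). They lie five bonds apart on opposite sides of ring B, so neither can direct the other and each needs its own reagent control. C2 is the fragile one: it is a benzylic aryl ether β to a ketone. Base opens ring C to the hydroxychalcone, and acid can ionise the C2–O bond because ring B has oxygen para to C1'; either path erases the centre. The prenyl group next to a free phenol cyclises under strong acid, and the phloroglucinol ring A is easily halogenated or oxidised. The feature that invites the key step is in ring C: C4 is an acyl carbon on ring A and C3 a methylene next to C2. Both can be carried as electrophiles (thioester and primary bromide), so ring C can be closed between them by reduction with C2 already configured. A second feature helps: a prenyl group ortho to the 3'-hydroxyl is the Claisen retron of a 3'-O-(1,1-dimethylallyl) ether, and C2' is the only free ortho position.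

## Retrosynthesis

**20 ⇒ 19.** The last cut removes only protecting groups: two methoxymethyl ethers on ring A and a silyl ether on the pyran carbinol. One acid solvolysis must take off all three without cyclising the prenyl group onto the 3'-hydroxyl.

**19 ⇒ 18.** The C2'–CH2 bond of the prenyl group is cut by a retro-Claisen step, giving the 3'-O-(1,1-dimethylallyl) ether 18. This is preferred to carrying the prenyl group from the start because a trisubstituted alkene three atoms from C1' would lie within cyclisation range of a C3 radical. The terminal alkene of 18 is eight atoms away. The forward step must send the allyl group to C2', the only ortho carbon bearing hydrogen.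

**18 ⇒ 17.** Ring C is opened at C3–C4, giving thioester 17 with a primary bromide at C3. The neighbouring cuts are less attractive here:
- C4–C4a (Friedel–Crafts) requires acid on a molecule with an ionisable C2–O bond.
- O1–C2 (oxa-Michael of a chalcone) makes C2 under equilibrating conditions.

Cutting C3–C4 leaves C2 untouched and joins two carbons of like polarity under neutral reducing conditions. The forward reaction must be an intramolecular acyl–alkyl cross-coupling that is faster than loss of the β-aryloxy group from C3.

**17 ⇒ 16 ⇒ 15.** The 2-pyridyl thioester comes from acid 16 by redox condensation, and 16 from aldehyde 15 by chlorite oxidation. An aldehyde is carried in place of an ester because no ester of this 2,6-dioxygenated benzoate could be cleaved next to a primary bromide, two acetals, a silyl ether and a tertiary allyl ether.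

**15 ⇒ 12 + 14.** The C2–O bond is cut, giving bromohydrin 12 and salicylaldehyde 14. This separates the molecule into its ring A and ring B halves at a bond that can be formed with inversion (Mitsunobu). The forward step needs an SN2 course at an electron-rich benzylic carbon; the bromomethyl group and the acidic phenol both favour that.

**14 ⇒ 13.** Two of the three hydroxyls of aldehyde 13 are protected; the one hydrogen-bonded to the formyl group stays free.

**12 ⇒ 11 ⇒ 9.** The carbinol of 12 comes from bromomethyl ketone 11 by catalyst-controlled reduction, which sets C2. Ketone 11 comes from methyl ketone 9 through silyl enol ether 10. The silyl triflate that makes 10 also protects the pyran carbinol, so no separate protection step is needed.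

**9 ⇒ 8 ⇒ 7 + 2.** The 1,1-dimethylallyl ether is reached from propargyl ether 8 by semihydrogenation, and 8 from phenol 7 and chloride 2. The same chloride 2 serves twice in the route.

**7 ⇒ 6 ⇒ 5.** The chromanol is traced to oxirane 6 by cutting the benzylic C4''–H bond, and 6 to chromene 5 by cutting both oxirane C–O bonds. A cis-alkene in a 2,2-dimethylchromene is among the best substrates for salen–manganese epoxidation. The benzylic position fixes the regiochemistry of the reductive opening, and the same hydrogenation removes the benzyl ether.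

**5 ⇒ 4 ⇒ 3 ⇒ 1 + 2.** The pyran ring is opened by a retro-propargyl-Claisen cascade to ether 4, which comes from 3 by benzylation and from acetophenone 1 and chloride 2. The acetyl group of 1 is the latent C2–C3 unit. The 4-hydroxyl of 1 is the more acidic one and the one to be alkylated first. Rearrangement can only go to C5 because C3 carries the benzyloxy group.

## Roads not taken

**Alternative 1:** The cut is across the two C–O bonds of an oxirane on the pyran ring. Chromene A1, with bromine at C6 and a methyl ether at C8, would be epoxidised with a chiral (salen)MnCl catalyst and NaOCl to epoxide A2, fixing the carbinol centre.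
- Merits: catalytic, reliable for cis-chromenes, and the aryl bromide is a handle for attaching C2 by halogen–metal exchange.
- Weak points: the strategy addresses only C3''. Ring C and C2 are left to a later, unspecified step, most naturally a chalcone cyclisation that does not control C2. The methyl ether at C8 must eventually be cleaved by a strong Lewis acid or thiolate in a molecule carrying a prenyl group and a base-labile ring C.
- Comparison: for the carbinol centre this road is as good as the chosen one, and the chosen plan uses the same epoxidation on chromene 5 (step 4). In its favour, every step of Alternative 1 is a known reaction, whereas the chosen plan rests on an untested ring closure. What the chosen plan sets against that is a defined answer for C2, fixed before ring closure and never exposed to an enolate, and a benzyl ether that leaves in the same operation that opens the oxirane.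

**Alternative 2:** The cut is at the O–C(CH3)2 bond of the pyran. Epoxy phenol A3, the (S)-epoxide of a 5-prenyl-4-hydroxybenzoate, would cyclise under mild acid by attack of the phenol on the tertiary epoxide carbon. The product is chromanol ester A4, with the carbinol configuration unchanged.
- Merits: no reductive step, no benzyl ether, and the prenyl precursor comes from the same Claisen chemistry used elsewhere; for the chromanol alone it is at least as short as the chosen sequence.
- Weak points: the phenol can also attack the secondary epoxide carbon (5-exo) and give a hydroxyisopropyl dihydrobenzofuran. The balance between the two modes depends on how cationic the transition state is. Epoxidation of a trisubstituted prenyl alkene by a chiral dioxirane is usually less selective than chromene epoxidation. The ester must then be turned into the two-carbon unit, and ring C is again not addressed.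
- Comparison: the chosen plan pays two extra operations (benzylation, hydrogenolysis) for a regiochemistry decided by the benzylic position and not by a 6-endo/5-exo competition.

**Alternative 3:** The cut is at C4–C4a. Acid A5, a (3S)-3-aryl-3-aryloxypropanoic acid made by asymmetric allylic etherification and chain oxidation, would be activated as a mixed anhydride. It would acylate the ortho carbon of its bis(silyloxy)phenyl ether to give flavanone A6, the tetrasilyl ether of the target.
- Merits: every step is known chemistry. The phloroglucinol ring is symmetric, so the acylation has no regiochemical question. A6 is one deprotection from the target, so the end game is shorter than the chosen one, and the prenyl group is already in place.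
- Weak points: the ring closure is run in acid. A5 has a C–O bond at an electron-rich benzylic carbon that can ionise or eliminate to the cinnamic acid. It has a prenyl group flanked by a silyloxy group, and aryl silyl ethers that both deactivate and crowd the carbon to be acylated.
- Comparison: in precedent and step count this road is better than the chosen one. The chosen plan sets against it a ring closure under neutral, reducing conditions with no acid, no base and no electrophilic aromatic substitution, so the C2–O bond and the masked prenyl group are not put at risk. That gain is real only if the nickel step works, which is why a known-chemistry fallback is kept in reserve.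

Key step: step 14

Assumption: the (S,S)-configured salen–manganese catalyst is taken to give the (3S,4S)-oxide of chromene 5, as for other 6-acyl- and 6-cyano-2,2-dimethylchromenes, and the (S)-oxazaborolidine to give the (S)-bromohydrin, as for phenacyl halides; if either sense were reversed, the mirror-image catalyst would be used.

## Route

Step 1
Reactants: 1 1-(3,4-dihydroxyphenyl)ethan-1-one; 2 3-chloro-3-methylbut-1-yne
Product: 3 1-[3-hydroxy-4-(2-methylbut-3-yn-2-yloxy)phenyl]ethan-1-one
Conditions: DBU (1.05 equiv), CuCl2 (1 mol%), MeCN, 0 °C, argon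
Reagents that add atoms: none
Why: Copper-catalysed propargylic etherification of a phenol; the 4-hydroxyl, para to the acetyl group, is the more acidic and is the only one ionised by one equivalent of base, so the tertiary propargyl ether should form there.

Step 2
Reactants: 3 1-[3-hydroxy-4-(2-methylbut-3-yn-2-yloxy)phenyl]ethan-1-one
Product: 4 1-[3-(benzyloxy)-4-(2-methylbut-3-yn-2-yloxy)phenyl]ethan-1-one
Conditions: BnBr, K2CO3, DMF, 25 °C
Reagents that add atoms: benzyl bromide, BrCc1ccccc1
Why: Williamson etherification of the remaining phenol; benzyl is chosen because it leaves in step 5 at no extra cost and protects the phenol from hypochlorite in step 4.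

Step 3
Reactants: 4 1-[3-(benzyloxy)-4-(2-methylbut-3-yn-2-yloxy)phenyl]ethan-1-one
Product: 5 1-[8-(benzyloxy)-2,2-dimethyl-2H-chromen-6-yl]ethan-1-one
Conditions: N,N-diethylaniline, 180 °C
Reagents that add atoms: none
Why: Aromatic propargyl Claisen rearrangement to C5, the only free ortho carbon, followed by 1,5-hydrogen shift and 6π-oxa-electrocyclisation, the standard entry to 2,2-dimethyl-2H-chromenes.

Step 4
Reactants: 5 1-[8-(benzyloxy)-2,2-dimethyl-2H-chromen-6-yl]ethan-1-one
Product: 6 1-[(3S,4S)-8-(benzyloxy)-3,4-epoxy-2,2-dimethyl-3,4-dihydro-2H-chromen-6-yl]ethan-1-one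
Conditions: (S,S)-(salen)MnCl [salen = N,N'-bis(3,5-di-tert-butylsalicylidene)cyclohexane-1,2-diamine dianion] (4 mol%), aq. NaOCl (pH 11.3), 4-phenylpyridine N-oxide, CH2Cl2, 0 °C
Reagents that add atoms: sodium hypochlorite, [Na+].[O-]Cl
Why: Jacobsen–Katsuki epoxidation of a cis, aryl-conjugated alkene in a 2,2-dimethylchromene, the best substrate class for this catalyst; the chiral salen ligand selects the alkene face and sets C3 (the later carbinol centre) and C4 together.

Step 5
Reactants: 6 1-[(3S,4S)-8-(benzyloxy)-3,4-epoxy-2,2-dimethyl-3,4-dihydro-2H-chromen-6-yl]ethan-1-one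
Product: 7 1-[(3S)-3,8-dihydroxy-2,2-dimethyl-3,4-dihydro-2H-chromen-6-yl]ethan-1-one
Conditions: H2 (1 atm), Pd/C, EtOAc, 25 °C, stopped at two equivalents of H2
Reagents that add atoms: none
Why: Catalytic hydrogenolysis cleaves the benzylic C4–O bond of the oxirane and the benzyl ether, both faster than reduction of an aryl ketone; the C3–O bond is not benzylic and stays, so the (3S) configuration is kept.

Step 6
Reactants: 7 1-[(3S)-3,8-dihydroxy-2,2-dimethyl-3,4-dihydro-2H-chromen-6-yl]ethan-1-one; 2 3-chloro-3-methylbut-1-yne
Product: 8 1-[(3S)-3-hydroxy-2,2-dimethyl-8-(2-methylbut-3-yn-2-yloxy)-3,4-dihydro-2H-chromen-6-yl]ethan-1-one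
Conditions: DBU (1.1 equiv), CuCl2 (1 mol%), MeCN, 0 °C
Reagents that add atoms: none
Why: The same copper-catalysed propargylic etherification as in step 1; only the phenol is ionised by DBU, so the secondary alcohol is left alone.

Step 7
Reactants: 8 1-[(3S)-3-hydroxy-2,2-dimethyl-8-(2-methylbut-3-yn-2-yloxy)-3,4-dihydro-2H-chromen-6-yl]ethan-1-one
Product: 9 1-[(3S)-3-hydroxy-2,2-dimethyl-8-(2-methylbut-3-en-2-yloxy)-3,4-dihydro-2H-chromen-6-yl]ethan-1-one
Conditions: H2 (1 atm), Pd/CaCO3 poisoned with Pb(OAc)2 (Lindlar), quinoline, EtOAc, 25 °C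
Reagents that add atoms: none
Why: Lindlar semihydrogenation of a terminal alkyne stops at the alkene and leaves the aryl ketone; this is the usual way to 1,1-dimethylallyl aryl ethers.

Step 8
Reactants: 9 1-[(3S)-3-hydroxy-2,2-dimethyl-8-(2-methylbut-3-en-2-yloxy)-3,4-dihydro-2H-chromen-6-yl]ethan-1-one
Product: 11 2-bromo-1-[(3S)-3-[(tert-butyldimethylsilyl)oxy]-2,2-dimethyl-8-(2-methylbut-3-en-2-yloxy)chroman-6-yl]ethan-1-one, via silyl enol ether 10 (not isolated)
Conditions: TBSOTf (2.4 equiv), Et3N, CH2Cl2, 0 °C; aq. NaHCO3 work-up; crude 10, NBS (1.05 equiv), THF, 0 °C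
Reagents that add atoms: tert-butyldimethylsilyl trifluoromethanesulfonate, CC(C)(C)[Si](C)(C)OS(=O)(=O)C(F)(F)F; N-bromosuccinimide, BrN1C(=O)CCC1=O
Why: Silyl triflate and amine silylate the carbinol and convert the methyl ketone into its silyl enol ether; bromination of that enol ether with NBS is much faster than attack on the arene or the terminal alkene and gives the bromomethyl ketone.

Step 9
Reactants: 11 2-bromo-1-[(3S)-3-[(tert-butyldimethylsilyl)oxy]-2,2-dimethyl-8-(2-methylbut-3-en-2-yloxy)chroman-6-yl]ethan-1-one
Product: 12 (1S)-2-bromo-1-[(3S)-3-[(tert-butyldimethylsilyl)oxy]-2,2-dimethyl-8-(2-methylbut-3-en-2-yloxy)chroman-6-yl]ethan-1-ol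
Conditions: (S)-2-methyl-CBS-oxazaborolidine (20 mol%), catecholborane (1.8 equiv), toluene, −78 °C; pH 7 buffer
Reagents that add atoms: none
Why: Corey–Bakshi–Shibata reduction with aryl as the large and bromomethyl as the small group; the (S)-catalyst delivers hydride to the face that gives the (S)-bromohydrin (S because CH2Br outranks aryl), and catecholborane at low temperature does not hydroborate the terminal alkene. Minor stereoisomers from steps 4 and 9 are diastereomers of 12 and can be removed from here on.

Step 10
Reactants: 13 2,4,6-trihydroxybenzaldehyde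
Product: 14 2-hydroxy-4,6-bis(methoxymethoxy)benzaldehyde
Conditions: MOMCl (2.2 equiv), i-Pr2NEt, CH2Cl2, 0 to 25 °C
Reagents that add atoms: chloromethyl methyl ether, COCCl
Why: Acetal protection of phenols; the hydroxyl hydrogen-bonded to the formyl group is the least nucleophilic and should remain free, as with related 2-acyl phloroglucinols.

Step 11
Reactants: 12 (1S)-2-bromo-1-[(3S)-3-[(tert-butyldimethylsilyl)oxy]-2,2-dimethyl-8-(2-methylbut-3-en-2-yloxy)chroman-6-yl]ethan-1-ol; 14 2-hydroxy-4,6-bis(methoxymethoxy)benzaldehyde
Product: 15 2-{(1R)-2-bromo-1-[(3S)-3-[(tert-butyldimethylsilyl)oxy]-2,2-dimethyl-8-(2-methylbut-3-en-2-yloxy)chroman-6-yl]ethoxy}-4,6-bis(methoxymethoxy)benzaldehyde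
Conditions: PPh3, DIAD, toluene, 0 °C
Reagents that add atoms: none
Why: Mitsunobu etherification with inversion at the carbinol carbon; the salicylaldehyde-type phenol is acidic enough to be a good pronucleophile, and the electron-withdrawing bromomethyl group disfavours ionisation of the alkoxyphosphonium ion, so the (1S)-alcohol should give the (1R)-ether.

Step 12
Reactants: 15 2-{(1R)-2-bromo-1-[(3S)-3-[(tert-butyldimethylsilyl)oxy]-2,2-dimethyl-8-(2-methylbut-3-en-2-yloxy)chroman-6-yl]ethoxy}-4,6-bis(methoxymethoxy)benzaldehyde
Product: 16 2-{(1R)-2-bromo-1-[(3S)-3-[(tert-butyldimethylsilyl)oxy]-2,2-dimethyl-8-(2-methylbut-3-en-2-yloxy)chroman-6-yl]ethoxy}-4,6-bis(methoxymethoxy)benzoic acid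
Conditions: NaClO2, NaH2PO4, 2-methylbut-2-ene (large excess), t-BuOH/THF/H2O, 0 to 25 °C
Reagents that add atoms: sodium chlorite, [Na+].[O-]Cl=O
Why: Pinnick oxidation of an aryl aldehyde under buffered, weakly acidic conditions that spare the bromide, the acetals and the silyl ether; the excess alkene scavenges hypochlorous acid before it can chlorinate ring A.

Step 13
Reactants: 16 2-{(1R)-2-bromo-1-[(3S)-3-[(tert-butyldimethylsilyl)oxy]-2,2-dimethyl-8-(2-methylbut-3-en-2-yloxy)chroman-6-yl]ethoxy}-4,6-bis(methoxymethoxy)benzoic acid
Product: 17 S-(pyridin-2-yl) 2-{(1R)-2-bromo-1-[(3S)-3-[(tert-butyldimethylsilyl)oxy]-2,2-dimethyl-8-(2-methylbut-3-en-2-yloxy)chroman-6-yl]ethoxy}-4,6-bis(methoxymethoxy)benzenecarbothioate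
Conditions: 2,2'-dipyridyl disulfide, PPh3, CH2Cl2, 25 °C
Reagents that add atoms: 2,2'-dipyridyl disulfide, c1ccc(SSc2ccccn2)nc1
Why: Mukaiyama redox condensation (the activation used in Corey–Nicolaou lactonisation) converts the acid to the 2-pyridyl thioester under neutral conditions; the hindered, β-branched primary bromide should not be alkylated by the thione at room temperature.

Step 14
Reactants: 17 S-(pyridin-2-yl) 2-{(1R)-2-bromo-1-[(3S)-3-[(tert-butyldimethylsilyl)oxy]-2,2-dimethyl-8-(2-methylbut-3-en-2-yloxy)chroman-6-yl]ethoxy}-4,6-bis(methoxymethoxy)benzenecarbothioate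
Product: 18 (2S)-2-[(3S)-3-[(tert-butyldimethylsilyl)oxy]-2,2-dimethyl-8-(2-methylbut-3-en-2-yloxy)chroman-6-yl]-5,7-bis(methoxymethoxy)chroman-4-one
Conditions: NiCl2·dme (10 mol%), 4,4'-di-tert-butyl-2,2'-bipyridine (12 mol%), Mn powder (3 equiv), DMA, 0.02 M, 25 °C
Reagents that add atoms: none
Why: Proposed new method: zerovalent nickel, formed from NiCl2·dme, the bipyridine and Mn, inserts into the acyl–sulfur bond of the 2-pyridyl thioester, a low-valent nickel species abstracts the bromine atom at C3, the primary radical is caught by the tethered acyl nickel, and reductive elimination from trivalent nickel forms the C3–C4 ketone bond; the closest known reaction type is the intermolecular nickel-catalysed reductive coupling of alkyl halides with 2-pyridyl thioesters or acid chlorides to ketones, which has not been used to close a ring of this kind. Ring C closes as a six-membered ring by C(sp3)–C(acyl) reductive elimination from a seven-membered nickelacycle, not by radical attack on a π bond. No stereocentre is formed: C2 is already configured in 17 and its descriptor changes from R to S only because the CIP priorities change, and with neither enolate nor acid present it can neither open to a chalcone nor ionise. The step needs acyl–alkyl cross-coupling within one molecule in preference to dimerisation; the different activation modes of thioester (two-electron insertion) and bromide (halogen-atom abstraction), the tether and the dilution should secure that. It also needs ring closure to outrun loss of the β-aryloxy group from C3; a free radical and a short-lived trivalent alkyl nickel, rather than an alkylmanganese or alkylzinc species, keep that path slow. The only alkene is the terminal one of the 1,1-dimethylallyl ether, eight atoms from C3 and outside radical cyclisation range.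

Step 15
Reactants: 18 (2S)-2-[(3S)-3-[(tert-butyldimethylsilyl)oxy]-2,2-dimethyl-8-(2-methylbut-3-en-2-yloxy)chroman-6-yl]-5,7-bis(methoxymethoxy)chroman-4-one
Product: 19 (2S)-2-[(3S)-3-[(tert-butyldimethylsilyl)oxy]-8-hydroxy-2,2-dimethyl-7-(3-methylbut-2-en-1-yl)chroman-6-yl]-5,7-bis(methoxymethoxy)chroman-4-one
Conditions: Eu(fod)3 (10 mol%), CHCl3, 60 °C
Reagents that add atoms: none
Why: Europium-catalysed aromatic Claisen rearrangement of a 1,1-dimethylallyl aryl ether; the [3,3] shift delivers the allyl group with transposition (hence prenyl) to C2' (C7 of the chroman), the only ortho carbon bearing hydrogen, and tautomerisation restores the phenol. The mild Lewis acid leaves the acetals, the silyl ether and C2 untouched.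

Step 16
Reactants: 19 (2S)-2-[(3S)-3-[(tert-butyldimethylsilyl)oxy]-8-hydroxy-2,2-dimethyl-7-(3-methylbut-2-en-1-yl)chroman-6-yl]-5,7-bis(methoxymethoxy)chroman-4-one
Product: 20 (2S)-5,7-dihydroxy-2-[(3S)-3,8-dihydroxy-2,2-dimethyl-7-(3-methylbut-2-en-1-yl)chroman-6-yl]chroman-4-one
Conditions: 3 M aq. HCl, MeOH/THF, 45 °C
Reagents that add atoms: none
Why: Acid-catalysed solvolysis removes both methoxymethyl acetals and the secondary silyl ether in one operation; such conditions are routinely used on prenylated flavanones and should be mild enough to avoid cyclisation of the prenyl group or opening of ring C.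

## Compound list

1 | 1-(3,4-dihydroxyphenyl)ethan-1-one | CC(=O)c1ccc(O)c(O)c1 | starting material
2 | 3-chloro-3-methylbut-1-yne | C#CC(C)(C)Cl | starting material
3 | 1-[3-hydroxy-4-(2-methylbut-3-yn-2-yloxy)phenyl]ethan-1-one | CC(=O)c1ccc(OC(C)(C)C#C)c(O)c1 | intermediate
4 | 1-[3-(benzyloxy)-4-(2-methylbut-3-yn-2-yloxy)phenyl]ethan-1-one | CC(=O)c1ccc(OC(C)(C)C#C)c(OCc2ccccc2)c1 | intermediate
5 | 1-[8-(benzyloxy)-2,2-dimethyl-2H-chromen-6-yl]ethan-1-one | CC(=O)c1cc(OCc2ccccc2)c3OC(C)(C)C=Cc3c1 | intermediate
6 | 1-[(3S,4S)-8-(benzyloxy)-3,4-epoxy-2,2-dimethyl-3,4-dihydro-2H-chromen-6-yl]ethan-1-one | CC(=O)c1cc(OCc2ccccc2)c3OC(C)(C)[C@H]4O[C@H]4c3c1 | intermediate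
7 | 1-[(3S)-3,8-dihydroxy-2,2-dimethyl-3,4-dihydro-2H-chromen-6-yl]ethan-1-one | CC(=O)c1cc(O)c2OC(C)(C)[C@@H](O)Cc2c1 | intermediate
8 | 1-[(3S)-3-hydroxy-2,2-dimethyl-8-(2-methylbut-3-yn-2-yloxy)-3,4-dihydro-2H-chromen-6-yl]ethan-1-one | CC(=O)c1cc(OC(C)(C)C#C)c2OC(C)(C)[C@@H](O)Cc2c1 | intermediate
9 | 1-[(3S)-3-hydroxy-2,2-dimethyl-8-(2-methylbut-3-en-2-yloxy)-3,4-dihydro-2H-chromen-6-yl]ethan-1-one | CC(=O)c1cc(OC(C)(C)C=C)c2OC(C)(C)[C@@H](O)Cc2c1 | intermediate
10 | (3S)-3-[(tert-butyldimethylsilyl)oxy]-6-{1-[(tert-butyldimethylsilyl)oxy]ethenyl}-2,2-dimethyl-8-(2-methylbut-3-en-2-yloxy)chromane | C=C(O[Si](C)(C)C(C)(C)C)c1cc(OC(C)(C)C=C)c2OC(C)(C)[C@@H](O[Si](C)(C)C(C)(C)C)Cc2c1 | intermediate (not isolated)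
11 | 2-bromo-1-[(3S)-3-[(tert-butyldimethylsilyl)oxy]-2,2-dimethyl-8-(2-methylbut-3-en-2-yloxy)chroman-6-yl]ethan-1-one | O=C(CBr)c1cc(OC(C)(C)C=C)c2OC(C)(C)[C@@H](O[Si](C)(C)C(C)(C)C)Cc2c1 | intermediate
12 | (1S)-2-bromo-1-[(3S)-3-[(tert-butyldimethylsilyl)oxy]-2,2-dimethyl-8-(2-methylbut-3-en-2-yloxy)chroman-6-yl]ethan-1-ol | C=CC(C)(C)Oc1cc([C@H](O)CBr)cc2c1OC(C)(C)[C@@H](O[Si](C)(C)C(C)(C)C)C2 | intermediate
13 | 2,4,6-trihydroxybenzaldehyde | O=Cc1c(O)cc(O)cc1O | starting material
14 | 2-hydroxy-4,6-bis(methoxymethoxy)benzaldehyde | COCOc1cc(O)c(C=O)c(OCOC)c1 | intermediate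
15 | 2-{(1R)-2-bromo-1-[(3S)-3-[(tert-butyldimethylsilyl)oxy]-2,2-dimethyl-8-(2-methylbut-3-en-2-yloxy)chroman-6-yl]ethoxy}-4,6-bis(methoxymethoxy)benzaldehyde | C=CC(C)(C)Oc1cc([C@H](CBr)Oc3cc(OCOC)cc(OCOC)c3C=O)cc2c1OC(C)(C)[C@@H](O[Si](C)(C)C(C)(C)C)C2 | intermediate
16 | 2-{(1R)-2-bromo-1-[(3S)-3-[(tert-butyldimethylsilyl)oxy]-2,2-dimethyl-8-(2-methylbut-3-en-2-yloxy)chroman-6-yl]ethoxy}-4,6-bis(methoxymethoxy)benzoic acid | C=CC(C)(C)Oc1cc([C@H](CBr)Oc3cc(OCOC)cc(OCOC)c3C(=O)O)cc2c1OC(C)(C)[C@@H](O[Si](C)(C)C(C)(C)C)C2 | intermediate
17 | S-(pyridin-2-yl) 2-{(1R)-2-bromo-1-[(3S)-3-[(tert-butyldimethylsilyl)oxy]-2,2-dimethyl-8-(2-methylbut-3-en-2-yloxy)chroman-6-yl]ethoxy}-4,6-bis(methoxymethoxy)benzenecarbothioate | C=CC(C)(C)Oc1cc([C@H](CBr)Oc3cc(OCOC)cc(OCOC)c3C(=O)Sc4ccccn4)cc2c1OC(C)(C)[C@@H](O[Si](C)(C)C(C)(C)C)C2 | intermediate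
18 | (2S)-2-[(3S)-3-[(tert-butyldimethylsilyl)oxy]-2,2-dimethyl-8-(2-methylbut-3-en-2-yloxy)chroman-6-yl]-5,7-bis(methoxymethoxy)chroman-4-one | C=CC(C)(C)Oc1cc([C@@H]2CC(=O)c3c(OCOC)cc(OCOC)cc3O2)cc2c1OC(C)(C)[C@@H](O[Si](C)(C)C(C)(C)C)C2 | intermediate
19 | (2S)-2-[(3S)-3-[(tert-butyldimethylsilyl)oxy]-8-hydroxy-2,2-dimethyl-7-(3-methylbut-2-en-1-yl)chroman-6-yl]-5,7-bis(methoxymethoxy)chroman-4-one | CC(C)=CCc1c([C@@H]2CC(=O)c3c(OCOC)cc(OCOC)cc3O2)cc2c(c1O)OC(C)(C)[C@@H](O[Si](C)(C)C(C)(C)C)C2 | intermediate
20 | (2S)-5,7-dihydroxy-2-[(3S)-3,8-dihydroxy-2,2-dimethyl-7-(3-methylbut-2-en-1-yl)chroman-6-yl]chroman-4-one | CC(C)=CCc1c([C@@H]2CC(=O)c3c(O)cc(O)cc3O2)cc2c(c1O)OC(C)(C)[C@@H](O)C2 | target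

## Step count and least certain steps

Total: 16 steps. Longest linear sequence: 15 steps (steps 1–9 and 11–16); step 10 is a one-step side branch.

**Step 14 (key step, proposed new method).** The most likely failure is fragmentation: the β-aryloxy group is lost from C3, either by β-scission of the radical or by β-elimination from an alkyl nickel, and the molecule splits into a styrene and a ring A phenol. Lesser risks are reduction of the C–Br bond without coupling, decarbonylation of the hindered aroyl nickel, and insertion of zerovalent nickel into the allylic C–O bond of the 1,1-dimethylallyl ether. The fallback uses known carbene chemistry and avoids both the metal and a carbon-centred radical. It sets out from aldehyde 15, two steps before the key step. The bromide is exchanged with NaI in acetone to give iodo aldehyde F1. F1 is treated with a thiazolium-derived N-heterocyclic carbene (3-benzyl-5-(2-hydroxyethyl)-4-methylthiazolium chloride, DBU, dioxane, warm). The Breslow intermediate formed at the formyl carbon displaces iodide at C3 in a 6-exo-tet alkylation, a known route from O-(2-haloethyl)salicylaldehydes to chroman-4-ones, and the route is rejoined at flavanone 18. The base must be kept catalytic and the temperature low to limit elimination and epimerisation at C2.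

**Step 11 (Mitsunobu etherification).** The alkoxyphosphonium ion sits on a benzylic carbon of an arene with oxygen para to it. Partial ionisation would erode the configuration at C2, and elimination to the bromostyrene is also possible. The fallback forms the same C–O bond from the other side, with retention. It sets out from ketone 9. Enol ether 10 is made as in step 8 and oxidised with mCPBA (Rubottom oxidation) to silyloxy ketone F2. CBS reduction with the (R)-oxazaborolidine and catecholborane gives alcohol F3. Its lithium alkoxide (LiHMDS, THF, low temperature, fluoroarene present from the start to outrun silyl migration) displaces fluoride from fluoro aldehyde F4, the 2-fluoro analogue of 14, made separately. This is a nucleophilic aromatic substitution that does not touch the stereocentre and gives ether F5. Buffered HF·pyridine removes the primary silyl group to give alcohol F6. PPh3 and NBS convert F6 into the bromide, rejoining the route at 15.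

**Step 5 (hydrogenolysis).** Over-reduction is the danger: the aryl ketone may be hydrogenated to the carbinol and further to the ethyl arene before both C–O cleavages are complete. The fallback separates the tasks and uses no catalytic hydrogenation. It sets out from epoxide 6. LiAlH4 opens the oxirane at the benzylic carbon and reduces the ketone, giving diol F7. MnO2 reoxidises only the benzylic carbinol to hydroxy ketone F8. BCl3 with pentamethylbenzene at −78 °C removes the benzyl ether, rejoining the route at 7.

**Step 16 (global deprotection).** The hindered silyl ether may need acid strong enough to start cyclisation of the prenyl group onto the 3'-hydroxyl. The fallback replaces one protic solvolysis by two orthogonal cleavages. It sets out from 19. Buffered HF·pyridine removes the silyl group to give diol F9. The two acetals are then cleaved with ZnBr2 and propane-1-thiol in CH2Cl2 at 0 °C, a thiol-transfer cleavage without protic acid, rejoining the route at 20.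

## Further compounds

F1 | step 14 | 2-{(1R)-1-[(3S)-3-[(tert-butyldimethylsilyl)oxy]-2,2-dimethyl-8-(2-methylbut-3-en-2-yloxy)chroman-6-yl]-2-iodoethoxy}-4,6-bis(methoxymethoxy)benzaldehyde | C=CC(C)(C)Oc1cc([C@H](CI)Oc3cc(OCOC)cc(OCOC)c3C=O)cc2c1OC(C)(C)[C@@H](O[Si](C)(C)C(C)(C)C)C2
F2 | step 11 | 2-[(tert-butyldimethylsilyl)oxy]-1-[(3S)-3-[(tert-butyldimethylsilyl)oxy]-2,2-dimethyl-8-(2-methylbut-3-en-2-yloxy)chroman-6-yl]ethan-1-one | C=CC(C)(C)Oc1cc(C(=O)CO[Si](C)(C)C(C)(C)C)cc2c1OC(C)(C)[C@@H](O[Si](C)(C)C(C)(C)C)C2
F3 | step 11 | (1R)-2-[(tert-butyldimethylsilyl)oxy]-1-[(3S)-3-[(tert-butyldimethylsilyl)oxy]-2,2-dimethyl-8-(2-methylbut-3-en-2-yloxy)chroman-6-yl]ethan-1-ol | C=CC(C)(C)Oc1cc([C@H](CO[Si](C)(C)C(C)(C)C)O)cc2c1OC(C)(C)[C@@H](O[Si](C)(C)C(C)(C)C)C2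
F4 | step 11 | 2-fluoro-4,6-bis(methoxymethoxy)benzaldehyde | COCOc1cc(F)c(C=O)c(OCOC)c1
F5 | step 11 | 2-{(1R)-2-[(tert-butyldimethylsilyl)oxy]-1-[(3S)-3-[(tert-butyldimethylsilyl)oxy]-2,2-dimethyl-8-(2-methylbut-3-en-2-yloxy)chroman-6-yl]ethoxy}-4,6-bis(methoxymethoxy)benzaldehyde | C=CC(C)(C)Oc1cc([C@H](CO[Si](C)(C)C(C)(C)C)Oc3cc(OCOC)cc(OCOC)c3C=O)cc2c1OC(C)(C)[C@@H](O[Si](C)(C)C(C)(C)C)C2
F6 | step 11 | 2-{(1R)-1-[(3S)-3-[(tert-butyldimethylsilyl)oxy]-2,2-dimethyl-8-(2-methylbut-3-en-2-yloxy)chroman-6-yl]-2-hydroxyethoxy}-4,6-bis(methoxymethoxy)benzaldehyde | C=CC(C)(C)Oc1cc([C@H](CO)Oc3cc(OCOC)cc(OCOC)c3C=O)cc2c1OC(C)(C)[C@@H](O[Si](C)(C)C(C)(C)C)C2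
F7 | step 5 | (3S)-8-(benzyloxy)-6-(1-hydroxyethyl)-2,2-dimethylchroman-3-ol (both epimers at the side-chain carbinol) | CC(O)c1cc(OCc2ccccc2)c3OC(C)(C)[C@@H](O)Cc3c1
F8 | step 5 | 1-[(3S)-8-(benzyloxy)-3-hydroxy-2,2-dimethyl-3,4-dihydro-2H-chromen-6-yl]ethan-1-one | CC(=O)c1cc(OCc2ccccc2)c3OC(C)(C)[C@@H](O)Cc3c1
F9 | step 16 | (2S)-2-[(3S)-3,8-dihydroxy-2,2-dimethyl-7-(3-methylbut-2-en-1-yl)chroman-6-yl]-5,7-bis(methoxymethoxy)chroman-4-one | CC(C)=CCc1c([C@@H]2CC(=O)c3c(OCOC)cc(OCOC)cc3O2)cc2c(c1O)OC(C)(C)[C@@H](O)C2
A1 | alternative 1 | 6-bromo-8-methoxy-2,2-dimethyl-2H-chromene | COc1cc(Br)cc2c1OC(C)(C)C=C2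
A2 | alternative 1 | (3S,4S)-6-bromo-3,4-epoxy-8-methoxy-2,2-dimethylchromane | COc1cc(Br)cc2c1OC(C)(C)[C@H]3O[C@@H]23
A3 | alternative 2 | methyl 3-{[(2S)-3,3-dimethyloxiran-2-yl]methyl}-4-hydroxy-5-(methoxymethoxy)benzoate | COC(=O)c1cc(C[C@@H]2OC2(C)C)c(O)c(OCOC)c1
A4 | alternative 2 | methyl (3S)-3-hydroxy-8-(methoxymethoxy)-2,2-dimethylchromane-6-carboxylate | COC(=O)c1cc2c(c(OCOC)c1)OC(C)(C)[C@@H](O)C2
A5 | alternative 3 | (3S)-3-[3,5-bis(triisopropylsilyloxy)phenoxy]-3-[(3S)-3-[(tert-butyldimethylsilyl)oxy]-2,2-dimethyl-7-(3-methylbut-2-en-1-yl)-8-(triisopropylsilyloxy)chroman-6-yl]propanoic acid | CC(C)=CCc1c([C@H](CC(=O)O)Oc3cc(O[Si](C(C)C)(C(C)C)C(C)C)cc(O[Si](C(C)C)(C(C)C)C(C)C)c3)cc2c(c1O[Si](C(C)C)(C(C)C)C(C)C)OC(C)(C)[C@@H](O[Si](C)(C)C(C)(C)C)C2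
A6 | alternative 3 | (2S)-2-[(3S)-3-[(tert-butyldimethylsilyl)oxy]-2,2-dimethyl-7-(3-methylbut-2-en-1-yl)-8-(triisopropylsilyloxy)chroman-6-yl]-5,7-bis(triisopropylsilyloxy)chroman-4-one | CC(C)=CCc1c([C@@H]2CC(=O)c3c(O[Si](C(C)C)(C(C)C)C(C)C)cc(O[Si](C(C)C)(C(C)C)C(C)C)cc3O2)cc2c(c1O[Si](C(C)C)(C(C)C)C(C)C)OC(C)(C)[C@@H](O[Si](C)(C)C(C)(C)C)C2
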